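4 questions are open on this bench; for each flask we reckon a ceiling and the shortfall below it.

| flask | electrophile | nucleophile | remark | time |
|---|---|---|---|---|
| Wednesday's | 0.30 M | 0.80 equiv | run made earlier |  |
| Monday's | 0.10 M | 0.80 equiv | run made earlier |  |
| alpha | 0.20 M | 0.800 equiv |  | 20 min |
| eta | 0.20 M | 1.00 equiv |  | 20 min |
| delta | 0.20 M | 1.40 equiv |  | 20 min |

| run | time / min | electrophile / % | target / % |
|---|---|---|---|
| Wednesday's | 1.00 | 62 | 39 |
| Wednesday's | 3.00 | 46 | 55 |
| Wednesday's | 6.00 | 35 | 67 |
| Wednesday's | 8.00 | 31 | 71 |
| Wednesday's | 12.0 | 24 | 75 |
| Monday's | 1.00 | 75 | 26 |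
| Monday's | 2.00 | 70 | 34 |
| Monday's | 3.00 | 65 | 41 |
| Monday's | 6.00 | 47 | 54 |
| Monday's | 12.0 | 36 | 68 |

(scatter of a reading: 2 percentage points)

- part of the electrophile that has reacted at the end, alpha
- part of the electrophile that has reacted at the end, eta
- part of the electrophile that has reacted at the end, delta
- what raising the equivalents of nucleophile from its lowest to its highest value here does to the part of the electrophile that has reacted (changes below 5 percentage points count as none) (it rises / it falls / no change)



In both earlier runs electrophile and target add up to about the whole charge, so we count them one for one. With 0.800 equiv of nucleophile, the limiting reagent, alpha can reach 80.0 %. This is its ceiling: the smaller of the nucleophile equivalents and the whole charge, as a fraction of the electrophile charged. Eta and delta have ceilings of 100 % and 100 %, so we expect the reacted part to rise.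

We reckon just the shortfall for alpha. At equal equivalents, a rate in both partners makes the fractions follow starting concentration times time. Wednesday's reading at 1.00 min and Monday's at 3.00 min share that product and show 38.0 % and 35.0 % reacted. Alpha's product, 240 M·s, is larger than Wednesday's last, 216 M·s. That reading stands 4 percentage points under the ceiling, so we expect alpha between 76.0 % and 80.0 %. Leave alpha's clock alone: from alpha to delta the ceiling moves by 20 points, more than the 4 points of that shortfall.

The forecast gives 77 %, 89 % and 98 % for alpha, eta and delta, and on the trend says it rises. Its ground: “With 0.80 equiv of nucleophile, a 1:1 reaction caps conversion at 80%”.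

The flasks give 77.8 %, 91.1 % and 99.5 %; on the trend, it rises, by 22 points. The forecast held.

    electrophile + nucleophile → acid set free + target (k = 0.0890 /M/s)
    nucleophile + acid set free ⇌ protonated nucleophile, settled at all times (K = 82.0 /M)
    crystals ⇌ acid set free, rate k3*(cs3 - [acid set free]) while solid is left; crystals form when [acid set free] > cs3 (solubility = 8.60 mM, k = 0.0240 /s)

Alpha ends 2.2 points under its ceiling of 80.0 %, and at 200 min it gives 80.0 %. Delta ends above alpha mainly because of the difference in equivalents of nucleophile: with alpha's equivalents, delta gives 77.8 % instead of 99.5 %. At 20 min, alpha has 1.5 % of its nucleophile free.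

A second flask like alpha, with 0.480 equiv of nucleophile, has a ceiling of 48.0 %. That flask gives 47.9 %.

The numbers in the tables stem from a simulated flask with made-up constants; the scatter is artificial.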